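The data stem from a simulated flask with constants of no real substance, and the scatter is random.

**Minutes on the teal flask**

The meeting opened on the reading at 120 min: teal L 40.2%, J 2.5%.

| flask | J | L | X | Z | remark | time |
|---|---|---|---|---|---|---|
| teal | 2.1 M | 2.1 M | 200 mM (held) | 3.6 mM | the very flask that is asked about, followed so far |  |
| ochre | 1.1 M | 1.1 M | 200 mM (held) | 3.6 mM | run made earlier |  |
| flask | 2.1 M | 2.1 M | 200 mM (held) | 3.6 mM |  | 5.0 h |

teal run (percent of the J and L together charged)

| time / min | L / % | J / % |
|---|---|---|
| 10.0 | 49.2 | 40.9 |
| 20.0 | 48.3 | 32.1 |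
| 30.0 | 48.0 | 25.2 |
| 60.0 | 45.0 | 11.6 |
| 120 | 40.2 | 2.5 |

ochre run (percent of the J and L together charged)

| time / h | L / % | J / % |
|---|---|---|
| 0.250 | 48.8 | 34.8 |
| 0.500 | 47.6 | 23.1 |
| 1.00 | 44.9 | 10.1 |
| 2.00 | 39.0 | 1.6 |
| 4.00 | 30.8 | 0.7 |

(scatter of a reading: 0.3 percentage points)

* whether the excess of L over J among what is left of the two reaches 95% by 5.0 h (yes / no)
* the highest excess of L over J among what is left of the two up to 5.0 h

- Z is single-handed; J and L are mirror images of each other, charged as a racemate, each of them at the stated concentration
- at the start none of X is in solution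

The first speaker took J and L each to be lost in proportion to its own amount, with its own constant and one shared factor of the medium that may change with time. Time then cancels from the ratio of their rates. With j and l the parts of J and L left of their own charges, the integral is j = l^s. Here s, the selectivity factor, is the ratio of the two constants. Each enantiomer starts at half of the total, so the last teal reading gave s = 13.7. She tried it on ochre: at 2.00 h, L 39.0% gives J 1.66%, and 1.6% was read.

The second speaker turned this into a target. An excess of 95% needs J/L of 0.0256, and with equal charges J/L equals j/l, which is l to the power (s minus one). So L must fall to 37.5% of the charge. The last two teal readings of L gave a pseudo-first-order constant of 0.113 h⁻¹. His estimate at that pace put teal L there at 2.62 h and at 28.7% by 5.0 h. He therefore committed to yes, with a top of 99.8%.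

The forecast also said yes, but with a lower top of 96.2%. Its maker read the ochre J of 0.7% as a hint of “a slow leak from L to J (racemisation)”.

The flask gives yes and 99.9%. The excess reached 95% at 2.50 h, with L at 37.6% of the charge.

    Q + Z + J → Z + D (k = 0.668 L² mol⁻² s⁻¹)
    Q + Z + L → Z + G (k = 0.0483 L² mol⁻² s⁻¹)
    X ⇌ Q, rate k3*(csat - [Q]) (kL = 0.0179 s⁻¹)
    Q → E (k = 1.41 × 10⁻⁵ s⁻¹)

At 5.00 h, teal L stands at 55% of its own charge. The rule then gives J 0.0287% of its own, and the flask holds 0.027%. On ochre at 4.00 h, L 30.8% gives J 0.0645%, which lies 0.63 percentage points below the reading, whose scatter is 0.3 points.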